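- Late in the earlier runs, ring and starting material fall together. Over the last 3 readings of each of the 3 runs, summed ring divided by summed starting material reads 0.746. Call this ring per starting material the balance ratio, ρ; it is a reading and carries their scatter.

| flask | starting material | remark | time |
|---|---|---|---|
| north-east | 0.12 M | run made earlier |  |
| west | 0.17 M | run made earlier |  |
| north | 0.26 M | run made earlier |  |
| blue | 0.12 M | one stirred flow tank at steady state, fed with the mixture as stated, mean residence time 100 h |  |
| red | 0.12 M | a single well-mixed tank run continuously and read at steady state, 20 h in it on average |  |
| grey | 0.12 M | a tube with plug flow, the mixed feed as stated, residence time 20 h | 20 h |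
| green | 0.12 M | a closed flask charged with all of it at once and left for 20 h | 20 h |

| run | time / h | ring / % | starting material / % |
|---|---|---|---|
| north-east | 1.00 | 35.2 | 51.4 |
| north-east | 3.00 | 31.1 | 42.2 |
| north-east | 6.00 | 26.3 | 36.2 |
| north-east | 8.00 | 23.1 | 30.7 |
| north-east | 12.0 | 18.8 | 28.3 |
| north-east | 15.0 | 17.7 | 21.3 |
| north-east | 20.0 | 14.3 | 22.0 |
| west | 1.33 | 34.5 | 44.8 |
| west | 2.00 | 30.5 | 41.2 |
| west | 3.00 | 29.4 | 37.9 |
| west | 5.00 | 24.8 | 32.4 |
| west | 6.00 | 21.4 | 30.3 |
| west | 10.0 | 18.1 | 22.6 |
| west | 15.0 | 14.4 | 19.1 |
| north | 0.833 | 31.0 | 45.1 |
| north | 2.50 | 25.6 | 34.1 |
| north | 5.00 | 21.4 | 26.3 |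
| north | 6.00 | 18.8 | 23.9 |
| north | 10.0 | 13.2 | 19.7 |
| north | 12.0 | 13.3 | 15.0 |
| north | 15.0 | 12.4 | 14.3 |

(readings scatter by 1 percentage point)

- the stated concentrations are those of everything mixed, before any reaction; amounts are the same in each set-up
- the numbers in the tables scatter with a standard deviation of 1 percentage point
- the earlier runs were made in a closed, stirred flask

- the set-up with the highest amount of ring at the outlet or at the end, in percent of the starting material put in ("none" if the first two lie within 2 percentage points) (blue / red / grey / green / none)
- amount of ring at the outlet or at the end, in percent of the starting material put in, blue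
- amount of ring at the outlet or at the end, in percent of the starting material put in, red
- amount of ring at the outlet or at the end, in percent of the starting material put in, grey
- amount of ring at the outlet or at the end, in percent of the starting material put in, green

- First rung: in the north-east run the first reading, at 1.00 h, already gives a ratio of 0.685. The exchange therefore comes close to its balance far sooner than the 20 h of the green and grey flasks, and you can treat it as a pre-equilibrium.
- So ring and starting material form one pool, and ring's share of it is ρ over one plus ρ, which is 42.7%. From here on you follow the pool.
- Middle rung: the pool drains over tens of hours, and faster from a richer charge. At 15.0 h the north run keeps 26.7%, less than the 39.0% of the north-east run.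
- Last rung: the stay in the vessel. Green and grey take every portion through the same 20 h from 0.12 M, so the north-east pool at that time, 36.3%, stands for both.
- My own reckoning multiplies share by pool and gives 15.5% ring for green and for grey, a little above the forecast's figure below.
- The forecast names red as best, with blue 12%, red 21.4%, grey 15% and green 15%. Its ground for the tanks is “A stirred tank suits second-order loss because the concentration stays low”.
- The flasks give red as best, with blue 14.6%, red 21.2%, grey 15.5% and green 15.5%, so the forecast held within its tolerance.

    starting material ⇌ ring (K = 0.720, k = 0.0210 /min)
    2 starting material ⇌ open dimer (K = 130 /M, k = 0.0220 /M/min)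

- In the red tank ring stays tied to starting material because of the undoing of ring into starting material: strike that step and the red tank's ring goes from 21.2% to 95.5%. With the step in place, ρ carries over to the tanks. Red holds 30.3% starting material, and ρ turns that into 22.6% ring against the 21.2% found. Blue holds 20.3% starting material, and ρ turns that into 15.1% ring against the 14.6% found.

Readings and results come from a simulation for an exercise, and the scatter is random.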